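**Plan**
- Retrosynthetic cuts (isochroman locants; primed = isoquinoline): the C7–CHO bond (back to C7–Br); the acetal bond C1–O6′ (1,3-dioxin ring); C1–C8a and C1–O2 of the pyran ring (C1 as CH2 from dimethoxymethane); the C3–C4 bond; the pyridine ring of the isoquinoline.
- Enabling feature: C1 (the acetal CH) is benzylic, α to the pyran oxygen O2 and para to the ring A hydroxyl on C6. As a CH2 it can be dehydrogenated to a p-quinone methide, which the 6′-OH of the isoquinoline, held on C3, captures.
- Forward: one dibromo silyl ether (5) feeds both halves. A Sonogashira coupling gives the ring A arylpropyne; lithiation/formylation, Sonogashira coupling and imine annulation give the isoquinoline (pyridine ring first), whose C7′–Br becomes CH2OH.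
- The halves are joined at C3–C4; then the pyran ring is closed, vinyl is oxidised to acetyl, the phenols are freed, the 1,3-dioxin ring is closed oxidatively, and the bromide is formylated last.
- Stereochemistry: C3 (R) and C4 (S) come together from a Ru–JOSIPHOS anti-(α-aryl)allylation (ligand control plus chair transition state); C1 (R) is dictated by C3 through the tether in the key step.

Key step: step 13

Remark: the JOSIPHOS antipode that delivers the (1R,2S) alcohol in step 9 is assumed to be fixed on a model alcohol/arylpropyne pair; TIPS = triisopropylsilyl.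

Step 1
Reactants: 1 1-bromo-3,5-dimethoxybenzene
Product: 3 2,5-dibromo-1,3-dimethoxybenzene, via (4-bromo-2,6-dimethoxyphenyl)lithium 2 (not isolated)
Conditions: LDA, THF, −78 °C; then BrCl2C–CCl2Br, −78 °C → rt
Reagents that add atoms: 1,2-dibromo-1,1,2,2-tetrachloroethane BrC(Cl)(Cl)C(Cl)(Cl)Br
Why: Directed ortho-metalation should remove the proton flanked by both methoxy groups (the same site that leads to 4-bromo-2,6-dimethoxybenzaldehyde when DMF is the electrophile), and the aryllithium is then brominated by the Br+ donor.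

Step 2
Reactants: 3 2,5-dibromo-1,3-dimethoxybenzene
Product: 4 2,5-dibromo-3-methoxyphenol
Conditions: NaSEt, DMF, 110 °C; then 1 M HCl
Reagents that add atoms: none
Why: Thiolate SN2 O-demethylation of a symmetric diether should stop after one methyl group, because the phenoxide formed makes loss of the second methyl far slower.

Step 3
Reactants: 4 2,5-dibromo-3-methoxyphenol
Product: 5 (2,5-dibromo-3-methoxyphenoxy)triisopropylsilane
Conditions: TIPSCl, imidazole, DMF, rt
Reagents that add atoms: chlorotriisopropylsilane CC(C)[Si](Cl)(C(C)C)C(C)C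
Why: Imidazole-promoted silylation of the phenol; the bulky TIPS ether is chosen because it later shields its own ortho position in steps 5 and 10 and falls off with fluoride.

Step 4
Reactants: 5 (2,5-dibromo-3-methoxyphenoxy)triisopropylsilane; 6 propyne
Product: 7 [2-bromo-3-methoxy-5-(prop-1-yn-1-yl)phenoxy]triisopropylsilane
Conditions: PdCl2(PPh3)2 (cat.), CuI (cat.), Et3N, THF, 50 °C, sealed tube
Reagents that add atoms: none
Why: Sonogashira coupling; oxidative addition should take place only at the bromide flanked by two hydrogens, the other bromide being buried between OMe and OTIPS.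

Step 5
Reactants: 5 (2,5-dibromo-3-methoxyphenoxy)triisopropylsilane
Product: 9 3,6-dibromo-2-methoxy-4-(triisopropylsilyloxy)benzaldehyde, via [3,6-dibromo-2-methoxy-4-(triisopropylsilyloxy)phenyl]lithium 8 (not isolated)
Conditions: LDA, THF, −78 °C; then DMF, −78 °C; 1 M HCl
Reagents that add atoms: N,N-dimethylformamide CN(C)C=O
Why: Directed ortho-metalation/formylation: of the two protons next to the C5 bromide, the one beside OMe is open and lithium-coordinating whereas the one beside OTIPS is shielded, and −78 °C keeps the ortho-bromoaryllithium from aryne formation or halogen migration.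

Step 6
Reactants: 9 3,6-dibromo-2-methoxy-4-(triisopropylsilyloxy)benzaldehyde; 6 propyne
Product: 10 3-bromo-2-methoxy-6-(prop-1-yn-1-yl)-4-(triisopropylsilyloxy)benzaldehyde
Conditions: PdCl2(PPh3)2 (cat.), CuI (cat.), Et3N, THF, 45 °C, sealed tube
Reagents that add atoms: none
Why: Sonogashira coupling at the bromide ortho to the formyl group (activated and accessible), leaving the bromide between OMe and OTIPS untouched.

Step 7
Reactants: 10 3-bromo-2-methoxy-6-(prop-1-yn-1-yl)-4-(triisopropylsilyloxy)benzaldehyde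
Product: 12 7-bromo-8-methoxy-3-methyl-6-(triisopropylsilyloxy)isoquinoline, via tert-butylimine 11 (not isolated)
Conditions: t-BuNH2, 4 Å MS, rt; then CuI (cat.), DMF, 100 °C
Reagents that add atoms: tert-butylamine CC(C)(C)N
Why: Iminoannulation of an o-alkynylbenzaldehyde: condensation to imine 11, copper-catalysed 6-endo-dig attack of nitrogen on the alkyne and loss of isobutene close the pyridine ring under neutral conditions that spare the silyl ether.

Step 8
Reactants: 12 7-bromo-8-methoxy-3-methyl-6-(triisopropylsilyloxy)isoquinoline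
Product: 13 [8-methoxy-3-methyl-6-(triisopropylsilyloxy)isoquinolin-7-yl]methanol
Conditions: Bu3SnCH2OH, XPhos Pd G3 (cat.), 1,4-dioxane, 100 °C
Reagents that add atoms: (tributylstannyl)methanol CCCC[Sn](CCCC)(CCCC)CO
Why: Stille hydroxymethylation of the aryl bromide with a bulky biarylphosphine palladium catalyst suited to di-ortho-substituted bromides; the base-free conditions keep the aryl silyl ether.

Step 9
Reactants: 13 [8-methoxy-3-methyl-6-(triisopropylsilyloxy)isoquinolin-7-yl]methanol; 7 [2-bromo-3-methoxy-5-(prop-1-yn-1-yl)phenoxy]triisopropylsilane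
Product: 16 (1R,2S)-2-[4-bromo-3-methoxy-5-(triisopropylsilyloxy)phenyl]-1-[8-methoxy-3-methyl-6-(triisopropylsilyloxy)isoquinolin-7-yl]but-3-en-1-ol, via aldehyde 14 (not isolated), via arylallene 15 (not isolated)
Conditions: H2Ru(CO)(PPh3)3 (cat.), JOSIPHOS SL-J009 (cat., the antipode that furnishes the 1R,2S alcohol), 2,4,6-(i-Pr)3C6H2SO3H (cat.), THF, 95 °C
Reagents that add atoms: none
Why: Ruthenium-catalysed hydrogen-transfer coupling of a 1-arylpropyne with a primary alcohol (carbonyl anti-(α-aryl)allylation): dehydrogenation gives aldehyde 14, alkyne-to-allene isomerisation and hydrometalation give an (E)-σ-allylruthenium that adds through a closed chair transition state (anti), and the JOSIPHOS ligand selects the aldehyde face, so C1 (R) and C2 (S) are set together.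

Step 10
Reactants: 16 (1R,2S)-2-[4-bromo-3-methoxy-5-(triisopropylsilyloxy)phenyl]-1-[8-methoxy-3-methyl-6-(triisopropylsilyloxy)isoquinolin-7-yl]but-3-en-1-ol; 17 dimethoxymethane
Product: 19 (3R,4S)-7-bromo-4-ethenyl-8-methoxy-3-[8-methoxy-3-methyl-6-(triisopropylsilyloxy)isoquinolin-7-yl]-6-(triisopropylsilyloxy)isochroman, via methoxymethyl ether 18 (not isolated)
Conditions: TMSOTf (3.5 equiv), CH2Cl2, 0 °C → rt; aq. NaHCO3
Reagents that add atoms: none
Why: Oxa-Pictet–Spengler cyclisation: acetal exchange gives 18, whose oxocarbenium ion should attack ring A ortho to OMe and para to the silyloxy group (the other ortho position is shielded by TIPS, the N-silylated isoquinoline is inert, and the arene outruns the vinyl group as nucleophile), leaving C3 and C4 untouched.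

Step 11
Reactants: 19 (3R,4S)-7-bromo-4-ethenyl-8-methoxy-3-[8-methoxy-3-methyl-6-(triisopropylsilyloxy)isoquinolin-7-yl]-6-(triisopropylsilyloxy)isochroman
Product: 20 1-[(3R,4S)-7-bromo-8-methoxy-3-[8-methoxy-3-methyl-6-(triisopropylsilyloxy)isoquinolin-7-yl]-6-(triisopropylsilyloxy)isochroman-4-yl]ethan-1-one
Conditions: PdCl2 (cat.), CuCl (co-catalyst), O2 (1 atm), DMF/H2O 7:1, rt
Reagents that add atoms: water O
Why: Tsuji–Wacker oxidation: Markovnikov hydroxypalladation of the terminal alkene should give the methyl ketone under near-neutral conditions that do not touch C4.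

Step 12
Reactants: 20 1-[(3R,4S)-7-bromo-8-methoxy-3-[8-methoxy-3-methyl-6-(triisopropylsilyloxy)isoquinolin-7-yl]-6-(triisopropylsilyloxy)isochroman-4-yl]ethan-1-one
Product: 21 1-[(3R,4S)-7-bromo-6-hydroxy-3-(6-hydroxy-8-methoxy-3-methylisoquinolin-7-yl)-8-methoxyisochroman-4-yl]ethan-1-one
Conditions: TBAF, AcOH (1:1), THF, 0 °C
Reagents that add atoms: none
Why: Fluoride cleavage of both aryl silyl ethers; the acetic acid buffer keeps the medium non-basic so that the stereocentre α to the ketone should not epimerise.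

Step 13
Reactants: 21 1-[(3R,4S)-7-bromo-6-hydroxy-3-(6-hydroxy-8-methoxy-3-methylisoquinolin-7-yl)-8-methoxyisochroman-4-yl]ethan-1-one
Product: 23 bromo acetal 1-[(1R,3R,4S)-7-bromo-6-hydroxy-8-methoxyisochroman-4-yl]ethan-1-one bridged from C1 (through O6′) to C3 (through C7′) by the 8′-methoxy-3′-methylisoquinoline unit, via quinone methide 22 (not isolated)
Conditions: DDQ (1.1 equiv), 4 Å MS, CH2Cl2, 0 °C → rt; aq. NaHCO3
Reagents that add atoms: none
Why: DDQ abstracts hydride from C1–H of the 6-hydroxyisochroman (a pseudo-axial C–H aligned with the ring A π system, α to O2 and para to the C6 hydroxyl), and loss of the phenolic proton gives the O2-stabilised p-quinone methide 22. The 6′-hydroxyl of the isoquinoline, held on C3, then adds to the methide carbon C1 in a 1,6-conjugate addition, forming the C1–O6′ bond and rearomatising ring A. The closest known reaction types are the DDQ oxidation of p-alkoxybenzyl ethers with capture by a neighbouring hydroxyl to give arylidene acetals and the quinone-methide-mediated oxidative closure of B-type to A-type proanthocyanidin linkages. The 1,3-dioxin ring closes in the 6-exo-trig mode. C1 becomes R under substrate control, because the tethered oxygen can only reach the face of C1 on which the C3 aryl group stands (1,3-diaxial bridge), so C3 fixes C1. The step needs oxidation of ring A at C1 rather than at C3 or on the isoquinolinol: the para-hydroxybenzyl ether of ring A is the better hydride donor than the electron-poor pyridine-fused phenol (which is also protonated by the hydroquinone as it forms), and once the bridge is closed the C1–H bond lies in the plane of ring A, which should stop further oxidation.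

Step 14
Reactants: 23 bromo acetal (target skeleton with Br on C7)
Product: 24 target, 1-[(1R,3R,4S)-7-formyl-6-hydroxy-8-methoxyisochroman-4-yl]ethan-1-one bridged from C1 (through O6′) to C3 (through C7′) by the 8′-methoxy-3′-methylisoquinoline unit
Conditions: Pd(OAc)2 (cat.), n-BuPAd2 (cat.), CO (5 bar), Et3SiH, Na2CO3, DMF, 80 °C
Reagents that add atoms: carbon monoxide [C-]#[O+]
Why: Palladium-catalysed reductive carbonylation of the aryl bromide (oxidative addition, CO insertion, Si–H transfer to the acyl-palladium) should install the formyl group without involving any stereocentre.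

**Compound list**
1 | 1-bromo-3,5-dimethoxybenzene | COc1cc(Br)cc(OC)c1 | starting material
2 | (4-bromo-2,6-dimethoxyphenyl)lithium | [Li]c1c(OC)cc(Br)cc1OC | intermediate (not isolated)
3 | 2,5-dibromo-1,3-dimethoxybenzene | COc1cc(Br)cc(OC)c1Br | intermediate
4 | 2,5-dibromo-3-methoxyphenol | COc1cc(Br)cc(O)c1Br | intermediate
5 | (2,5-dibromo-3-methoxyphenoxy)triisopropylsilane | COc1cc(Br)cc(O[Si](C(C)C)(C(C)C)C(C)C)c1Br | intermediate
6 | propyne | CC#C | starting material
7 | [2-bromo-3-methoxy-5-(prop-1-yn-1-yl)phenoxy]triisopropylsilane | CC#Cc1cc(OC)c(Br)c(O[Si](C(C)C)(C(C)C)C(C)C)c1 | intermediate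
8 | [3,6-dibromo-2-methoxy-4-(triisopropylsilyloxy)phenyl]lithium | [Li]c1c(OC)c(Br)c(O[Si](C(C)C)(C(C)C)C(C)C)cc1Br | intermediate (not isolated)
9 | 3,6-dibromo-2-methoxy-4-(triisopropylsilyloxy)benzaldehyde | O=Cc1c(OC)c(Br)c(O[Si](C(C)C)(C(C)C)C(C)C)cc1Br | intermediate
10 | 3-bromo-2-methoxy-6-(prop-1-yn-1-yl)-4-(triisopropylsilyloxy)benzaldehyde | CC#Cc1cc(O[Si](C(C)C)(C(C)C)C(C)C)c(Br)c(OC)c1C=O | intermediate
11 | (E)-N-tert-butyl aldimine of 10 | CC#Cc1cc(O[Si](C(C)C)(C(C)C)C(C)C)c(Br)c(OC)c1/C=N/C(C)(C)C | intermediate (not isolated)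
12 | 7-bromo-8-methoxy-3-methyl-6-(triisopropylsilyloxy)isoquinoline | Cc1cc2cc(O[Si](C(C)C)(C(C)C)C(C)C)c(Br)c(OC)c2cn1 | intermediate
13 | [8-methoxy-3-methyl-6-(triisopropylsilyloxy)isoquinolin-7-yl]methanol | Cc1cc2cc(O[Si](C(C)C)(C(C)C)C(C)C)c(CO)c(OC)c2cn1 | intermediate
14 | 8-methoxy-3-methyl-6-(triisopropylsilyloxy)isoquinoline-7-carbaldehyde | Cc1cc2cc(O[Si](C(C)C)(C(C)C)C(C)C)c(C=O)c(OC)c2cn1 | intermediate (not isolated)
15 | [2-bromo-3-methoxy-5-(propa-1,2-dien-1-yl)phenoxy]triisopropylsilane | C=C=Cc1cc(OC)c(Br)c(O[Si](C(C)C)(C(C)C)C(C)C)c1 | intermediate (not isolated)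
16 | (1R,2S)-2-[4-bromo-3-methoxy-5-(triisopropylsilyloxy)phenyl]-1-[8-methoxy-3-methyl-6-(triisopropylsilyloxy)isoquinolin-7-yl]but-3-en-1-ol | O[C@@H](c1c(O[Si](C(C)C)(C(C)C)C(C)C)cc2cc(C)ncc2c1OC)[C@H](c1cc(OC)c(Br)c(O[Si](C(C)C)(C(C)C)C(C)C)c1)C=C | intermediate
17 | dimethoxymethane | COCOC | starting material
18 | methoxymethyl ether of 16 | COCO[C@@H](c1c(O[Si](C(C)C)(C(C)C)C(C)C)cc2cc(C)ncc2c1OC)[C@H](c1cc(OC)c(Br)c(O[Si](C(C)C)(C(C)C)C(C)C)c1)C=C | intermediate (not isolated)
19 | (3R,4S)-7-bromo-4-ethenyl-8-methoxy-3-[8-methoxy-3-methyl-6-(triisopropylsilyloxy)isoquinolin-7-yl]-6-(triisopropylsilyloxy)isochroman | COc1c(Br)c(O[Si](C(C)C)(C(C)C)C(C)C)cc2c1CO[C@@H](c1c(O[Si](C(C)C)(C(C)C)C(C)C)cc3cc(C)ncc3c1OC)[C@H]2C=C | intermediate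
20 | 1-[(3R,4S)-7-bromo-8-methoxy-3-[8-methoxy-3-methyl-6-(triisopropylsilyloxy)isoquinolin-7-yl]-6-(triisopropylsilyloxy)isochroman-4-yl]ethan-1-one | COc1c(Br)c(O[Si](C(C)C)(C(C)C)C(C)C)cc2c1CO[C@@H](c1c(O[Si](C(C)C)(C(C)C)C(C)C)cc3cc(C)ncc3c1OC)[C@H]2C(C)=O | intermediate
21 | 1-[(3R,4S)-7-bromo-6-hydroxy-3-(6-hydroxy-8-methoxy-3-methylisoquinolin-7-yl)-8-methoxyisochroman-4-yl]ethan-1-one | COc1c(Br)c(O)cc2c1CO[C@@H](c1c(O)cc3cc(C)ncc3c1OC)[C@H]2C(C)=O | intermediate
22 | p-quinone methide of 21 (ring A as 6-oxocyclohexadiene with exocyclic C8a=C1 double bond; 3R,4S) | COC1=C(Br)C(=O)C=C2C1=CO[C@@H](c1c(O)cc3cc(C)ncc3c1OC)[C@H]2C(C)=O | intermediate (not isolated)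
23 | bromo acetal: 4-acetyl-7-bromo-6-hydroxy-8-methoxyisochroman bridged C1–O6′ and C3–C7′ by the 8′-methoxy-3′-methylisoquinoline unit; (1R,3R,4S) | COc1c(Br)c(O)cc2c1[C@H]1Oc3cc4cc(C)ncc4c(OC)c3[C@H](O1)[C@H]2C(C)=O | intermediate
24 | CNP0584953.1: the same bridged acetal with CHO on C7; (1R,3R,4S) | COc1c(C=O)c(O)cc2c1[C@H]1Oc3cc4cc(C)ncc4c(OC)c3[C@H](O1)[C@H]2C(C)=O | target

**Step count:** 14 steps in total. The longest linear sequence is 13 steps (steps 1, 2, 3, 5, 6, 7, 8, 9, 10, 11, 12, 13, 14 from compound 1); step 4 is the one-step side branch from 5 to 7.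

**Steps most likely to fail**

Step 9. The ruthenium catalyst may be held by the isoquinoline nitrogen, or it may distinguish the faces of the di-ortho-substituted aldehyde poorly, so that coupling stalls or the alcohol forms with low enantiomeric purity. The fallback sets out from 13 and 5 and returns at 16. Alcohol 13 would be oxidised with MnO2 to aldehyde 14, now isolated. Stille coupling of 5 with (E)-3-(tributylstannyl)prop-2-en-1-ol at the unhindered bromide should give (E)-3-[4-bromo-3-methoxy-5-(triisopropylsilyloxy)phenyl]prop-2-en-1-ol F1. CBr4/PPh3 should then give [2-bromo-5-[(E)-3-bromoprop-1-en-1-yl]-3-methoxyphenoxy]triisopropylsilane F2. A catalytic asymmetric Nozaki–Hiyama–Kishi reaction of 14 with F2 (CrCl2 cat., Mn, TMSCl, chiral salen or oxazoline–sulfonamide ligand) is anti-selective for γ-aryl allylchromium species and, after desilylating work-up, should give 16.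

Step 13. Hydride abstraction may occur at the wrong position (C3, activated by the isoquinolinol), or the free phenols may undergo oxidative coupling or over-oxidation instead of clean quinone methide formation. The fallback sets out from 16 and returns at 23; it brings C1 in at the aldehyde oxidation level so that no oxidant is needed. Oxa-Pictet–Spengler cyclisation of 16 with trimethyl orthoformate (TMSOTf, CH2Cl2) should give (3R,4S)-7-bromo-4-ethenyl-1,8-dimethoxy-3-[8-methoxy-3-methyl-6-(triisopropylsilyloxy)isoquinolin-7-yl]-6-(triisopropylsilyloxy)isochroman F3 as a mixture at C1. Tsuji–Wacker oxidation should give the methyl ketone 1-[(3R,4S)-7-bromo-1,8-dimethoxy-3-[8-methoxy-3-methyl-6-(triisopropylsilyloxy)isoquinolin-7-yl]-6-(triisopropylsilyloxy)isochroman-4-yl]ethan-1-one F4. Buffered fluoride should give the diphenol 1-[(3R,4S)-7-bromo-6-hydroxy-3-(6-hydroxy-8-methoxy-3-methylisoquinolin-7-yl)-1,8-dimethoxyisochroman-4-yl]ethan-1-one F5. Catalytic camphorsulfonic acid (CH2Cl2, 4 Å MS) then ionises the 1-methoxy group to the same para-hydroxy-stabilised oxocarbenium ion, on which O6′ closes with loss of methanol to give 23.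

Step 14. Hydride may be transferred to the aryl-palladium intermediate before CO inserts (hydrodebromination at the bromide flanked by OH and OMe), or the centre α to the ketone may epimerise under the hot, basic conditions. The fallback sets out from 23 and returns at 24. Base-free Stille coupling with tributyl(vinyl)stannane (XPhos Pd G3, dioxane, 90 °C) should give the C7-ethenyl analogue of 23 F6. Lemieux–Johnson cleavage (OsO4 cat., NaIO4, 2,6-lutidine, dioxane/H2O) of the styrene double bond should then give 24.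

**Further compounds**
F1 | step 9 | (E)-3-[4-bromo-3-methoxy-5-(triisopropylsilyloxy)phenyl]prop-2-en-1-ol | OC/C=C/c1cc(OC)c(Br)c(O[Si](C(C)C)(C(C)C)C(C)C)c1
F2 | step 9 | [2-bromo-5-[(E)-3-bromoprop-1-en-1-yl]-3-methoxyphenoxy]triisopropylsilane | BrC/C=C/c1cc(OC)c(Br)c(O[Si](C(C)C)(C(C)C)C(C)C)c1
F3 | step 13 | (3R,4S)-7-bromo-4-ethenyl-1,8-dimethoxy-3-[8-methoxy-3-methyl-6-(triisopropylsilyloxy)isoquinolin-7-yl]-6-(triisopropylsilyloxy)isochroman (both C1 epimers) | COc1c(Br)c(O[Si](C(C)C)(C(C)C)C(C)C)cc2c1C(OC)O[C@@H](c1c(O[Si](C(C)C)(C(C)C)C(C)C)cc3cc(C)ncc3c1OC)[C@H]2C=C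
F4 | step 13 | 1-[(3R,4S)-7-bromo-1,8-dimethoxy-3-[8-methoxy-3-methyl-6-(triisopropylsilyloxy)isoquinolin-7-yl]-6-(triisopropylsilyloxy)isochroman-4-yl]ethan-1-one (both C1 epimers) | COc1c(Br)c(O[Si](C(C)C)(C(C)C)C(C)C)cc2c1C(OC)O[C@@H](c1c(O[Si](C(C)C)(C(C)C)C(C)C)cc3cc(C)ncc3c1OC)[C@H]2C(C)=O
F5 | step 13 | 1-[(3R,4S)-7-bromo-6-hydroxy-3-(6-hydroxy-8-methoxy-3-methylisoquinolin-7-yl)-1,8-dimethoxyisochroman-4-yl]ethan-1-one (both C1 epimers) | COc1c(Br)c(O)cc2c1C(OC)O[C@@H](c1c(O)cc3cc(C)ncc3c1OC)[C@H]2C(C)=O
F6 | step 14 | C7-ethenyl analogue of 23 (ethenyl in place of bromine; 1R,3R,4S) | COc1c(C=C)c(O)cc2c1[C@H]1Oc3cc4cc(C)ncc4c(OC)c3[C@H](O1)[C@H]2C(C)=O
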